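- The stirred vessel holds a solid that feeds starting material into solution and a held gas phase that feeds dissolved gas, so the yield turns on what the dissolved starting material meets there.

solid substrate 0.80 M; gas phase 170 mM (held); protic impurity 0.160 M; time 80 min

    gas phase ⇌ dissolved gas, rate k1*(csat - [dissolved gas]) (k1 = 0.059 min⁻¹, csat = 170 mM)
    starting material → side product (k2 = 0.80 min⁻¹)
    starting material + protic impurity → quenched substrate (k3 = 0.057 M⁻¹ min⁻¹)
    dissolved gas → decomposed reagent (k4 = 0.13 min⁻¹)
    solid substrate ⇌ starting material, rate k5*(cs5 - [starting material]) while solid is left; crystals form when [starting material] > cs5 (cs5 = 0.094 M, k5 = 0.36 min⁻¹)
    starting material + dissolved gas → target (k6 = 10 M⁻¹ min⁻¹)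

- given per volume of solution although it is solid: solid substrate
- at the start none of the gas is dissolved
- at the start none of the solid substrate is in solution
- run time (flask): 80 min

- the target standing at 80 min, as a percentage of the solid substrate charged
- the change that raises the amount of target at 80 min, in percent of the solid substrate charged most ("none" if none brings more than 2 percentage points) (Thursday's / Monday's / Wednesday's / Saturday's / none)
- amount of target at 80 min, in percent of the solid substrate charged, after Saturday's

- Thursday's: doubling the saturation concentration of gas phase, all else as stated
- Monday's: doubling the solubility in step 5, all else as stated
- Wednesday's: doubling the dissolution coefficient of step 5, all else as stated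
- Saturday's: doubling the transfer coefficient of step 1, all else as stated

- Dissolved starting material becomes side product with constant 0.80 min⁻¹, while quenching at 0.00912 min⁻¹ is far slower. Target formation is pseudo-first-order in starting material, with a constant of 10 M⁻¹ min⁻¹ times the dissolved gas, so the split between target and side product moves with the dissolved gas.
- One extreme keeps starting material near nil. Dissolved gas then balances transfer against decomposition at 31.2% of saturation, and 39.9% of the starting material becomes target.
- The other extreme keeps the solution saturated with starting material. Dissolved gas falls to 5.23% of saturation, and 10.0% becomes target.
- The real flask lies between these two, with its starting material between none and saturation. Solving both balances together puts dissolved gas at 13.7% of saturation and starting material at 3.04% of the charge.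
- The gas share, the target constant over itself plus the side-product constant, is then 22.5%. The solid lasts about 31.9 min, shorter than the run, so I expect y to equal this share.
- The same balances give shares of 35.3% after Saturday's, 39.1% after Thursday's, 15.0% after Monday's and 17.5% after Wednesday's. I therefore pick Thursday's.
- The forecast, slightly below this reckoning on both amounts , gives 21.7%, Thursday's and 34%, holding that “more dissolved gas helps directly”.
- The flask gives 21.4%, and 33.7% after Saturday's, with Thursday's the best change at 16 percentage points. Its dissolved gas reads 13.2% of saturation at 8.00 min. The gas share, reckoned for the time while solid is left, contains no solid charge, so it is again 22.5% for the neighbour flask with 0.48 M of solid substrate, which holds target at 20.7% of its solid substrate charged at 80.0 min.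

(All constants are assumed, and the outcome is calculated.)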